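(Readings and results were computed on assumed constants.)

Count in equivalents of partner, since that is what your recipes change.

| setting | south-west | south | flask |
|---|---|---|---|
| starting material | 21 mM | 21 mM | 21 mM |
| partner | 1.5 equiv | 2.4 equiv | 1.10 equiv |
| remark | run made earlier | run made earlier |  |
| time |  |  | 2.5 h |

| run | time / min | mono adduct / % | starting material / % |
|---|---|---|---|
| south-west | 0.833 | 34.9 | 38.0 |
| south-west | 2.00 | 35.9 | 11.6 |
| south-west | 4.00 | 35.2 | 1.5 |
| south-west | 10.0 | 33.4 | 0.2 |
| south-west | 20.0 | 32.5 | 0.2 |
| south-west | 40.0 | 32.6 | 0 |
| south-west | 90.0 | 31.9 | 0 |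
| south | 0.833 | 45.9 | 20.9 |
| south | 2.00 | 49.8 | 3.5 |
| south | 4.00 | 47.9 | 0 |
| south | 10.0 | 43.7 | 0 |
| south | 20.0 | 41.2 | 0 |
| south | 40.0 | 39.1 | 0.2 |
| south | 90.0 | 40.3 | 1.5 |

(each reading ± 0.5 percentage points)

- the best time, 2.5 h at the latest, for mono adduct, in min
- the amount of mono adduct, in percent of the starting material charged, at that time
- earliest time at which at least nineteen twentieths of that best amount are there, in min
- latest time at which they still are



Build your flask one process at a time. With the main step alone, starting material + partner into mono adduct, 1.10 equiv covers the charge, so you expect 100 per cent mono adduct. The readings refuse this: the highest reading of the south-west run, with 1.5 equiv, is 35.9% after 2.00 min.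

So add a loss of mono adduct, and keep it crude. Take the peak reading divided by the equivalents charged, the yield per equivalent. In the south-west run it is 23.9%, which puts your flask at 26.3%.

The rest is a small correction. The south run reads 20.8% per equivalent, so between these two runs the yield falls by 3.54% for each equivalent added. Call this fall, with 21 mM of starting material held, the yield slope. Walking back from 1.5 equiv to your 1.10 equiv gives 25.3% per equivalent. That adds 1.6 percentage points, and since the readings carry their scatter I commit to about 27.8% mono adduct. I reckon no times.

The forecast says 28% at 2.5 min, with a window from 1.2 min to 0.2 h. Its ground is that “More partner gives more mono”.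

The flask gives 27.8% at 1.56 min, and its window runs from 0.910 min to 0.0506 h, all three times earlier than the forecast's.

    partner + double product → tris adduct (k = 0.111 M⁻¹ s⁻¹)
    starting material + partner → mono adduct (k = 0.599 M⁻¹ s⁻¹)
    partner + mono adduct → double product (k = 0.0196 M⁻¹ s⁻¹)
    starting material + mono adduct → side product (k = 1.00 M⁻¹ s⁻¹)
    partner → decomposed reagent (k = 0.00175 s⁻¹)

Take away the conversion of starting material + mono adduct into side product, and the peak of this flask goes from 27.8% to 79.6%, the largest single effect. The yield slope puts the neighbour with 0.660 equiv of partner at 17.7%. That neighbour reaches 17.1% of mono adduct at its best, and 97.9% of its starting material ends as side product.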